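**Retrosynthetic overview**
1. Target 17 ⇐ bis-MOM ether 16 (two MOM ethers removed last, under non-enolising conditions).
2. Ring C, the C3–C4 bond and the C3 stereocentre ⇐ one carbene-catalysed closure: the ring A aldehyde, as an acyl anion equivalent, adds 1,6 to a ring B para-quinone methide released in situ from 13.
3. 13 ⇐ ring A salicylaldehyde 7 + ring B styrene oxide 11 (phenoxide opening of the epoxide, then acetylation).
4. 7 ⇐ 2,4,6-trihydroxybenzaldehyde 1 (bis-MOM, O-prenylation, para-Claisen–Cope); 11 ⇐ 4-hydroxybenzaldehyde 8 (C-prenylation, silylation, Corey–Chaykovsky).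
5. Ring order: rings A and B are bought as arenes; ring C is the only ring formed (step 8).

**Assumptions**
- The SMILES is read as the (3R)-isoflavanone.
- The sense of induction of the aminoindanol triazolium salt in step 8 is not established for this new closure. The (5aS,10bR) salt is written and taken to give 3R. If the first run (chiral HPLC, ECD) shows 3S, the mirror-image salt is used with nothing else changed.
- Abbreviations: prenyl = 3-methylbut-2-en-1-yl; MOM = methoxymethyl; TIPS = tri(propan-2-yl)silyl.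

**Route**

Step 1
Reactants: 1 2,4,6-trihydroxybenzaldehyde
Product: 2 2-hydroxy-4,6-bis(methoxymethoxy)benzaldehyde
Conditions: MOMCl (2.2 equiv), i-Pr2NEt (2.5 equiv), CH2Cl2, 0 °C → rt
Reagents that add atoms: chloromethyl methyl ether (MOMCl), COCCl
Why: Williamson-type MOM protection takes the para-hydroxyl and one ortho-hydroxyl, while the second ortho-hydroxyl stays locked in the hydrogen bond to the aldehyde and is left free; no stereocentre is formed.

Step 2
Reactants: 2 2-hydroxy-4,6-bis(methoxymethoxy)benzaldehyde; 3 1-bromo-3-methylbut-2-ene (prenyl bromide)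
Product: 4 2,4-bis(methoxymethoxy)-6-(prenyloxy)benzaldehyde
Conditions: K2CO3 (2 equiv), DMF, rt
Reagents that add atoms: none
Why: Williamson O-alkylation of the acidic chelated phenol with the allylic bromide in a dipolar aprotic solvent gives the aryl prenyl ether; no stereocentre is formed.

Step 3
Reactants: 4 2,4-bis(methoxymethoxy)-6-(prenyloxy)benzaldehyde
Product: 7 6-hydroxy-2,4-bis(methoxymethoxy)-3-prenylbenzaldehyde, via ortho-dienone 5 (not isolated), via para-dienone 6 (not isolated)
Conditions: PhNEt2, 200 °C, sealed tube, 2 h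
Reagents that add atoms: none
Why: Aromatic Claisen rearrangement to the free ortho carbon followed by a Cope shift (para-Claisen–Cope) moves the prenyl group to the carbon between the two MOM ethers, because the crowded 1,1-dimethylallyl dienone 5 relays faster than it enolises and dienone 6 then tautomerises to the chelated phenol, a course known for the corresponding acetophenone; 5 and 6 are racemic and transient, so no stereocentre remains.

Step 4
Reactants: 8 4-hydroxybenzaldehyde; 3 1-bromo-3-methylbut-2-ene (prenyl bromide)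
Product: 9 4-hydroxy-3-prenylbenzaldehyde
Conditions: KOH (10% aq), rt, 24 h
Reagents that add atoms: none
Why: Ortho C-alkylation of the phenoxide in water, where the solvated oxygen is shielded and the para position is blocked by the formyl group, is a known if modest-yielding (about 25–30%) one-step entry to this aldehyde; no stereocentre is formed.

Step 5
Reactants: 9 4-hydroxy-3-prenylbenzaldehyde
Product: 10 3-prenyl-4-[tri(propan-2-yl)silyloxy]benzaldehyde
Conditions: TIPSCl (1.2 equiv), imidazole (2.5 equiv), DMF, rt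
Reagents that add atoms: triisopropylsilyl chloride (TIPSCl), CC(C)[Si](Cl)(C(C)C)C(C)C
Why: Imidazole-promoted silylation gives a bulky aryl silyl ether that tolerates the later carbonate step yet is cleaved by fluoride on demand; no stereocentre is formed.

Step 6
Reactants: 10 3-prenyl-4-[tri(propan-2-yl)silyloxy]benzaldehyde
Product: 11 rac-2-{3-prenyl-4-[tri(propan-2-yl)silyloxy]phenyl}oxirane
Conditions: Me3S+ I− (1.3 equiv), KHMDS (1.25 equiv), THF, −20 → 0 °C
Reagents that add atoms: trimethylsulfonium iodide, C[S+](C)C.[I-]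
Why: Corey–Chaykovsky epoxidation with the preformed sulfonium ylide transfers CH2 to the aldehyde without touching the prenyl alkene or the silyl ether; the new epoxide carbon is racemic, which is harmless because that centre is flattened in step 8.

Step 7
Reactants: 7 6-hydroxy-2,4-bis(methoxymethoxy)-3-prenylbenzaldehyde; 11 rac-2-{3-prenyl-4-[tri(propan-2-yl)silyloxy]phenyl}oxirane
Product: 13 rac-2-[2-formyl-3,5-bis(methoxymethoxy)-4-prenylphenoxy]-1-{3-prenyl-4-[tri(propan-2-yl)silyloxy]phenyl}ethyl acetate, via secondary alcohol 12 (not isolated)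
Conditions: K2CO3 (0.3 equiv), DMF, 80 °C; then Ac2O (2 equiv), Et3N (3 equiv), DMAP (cat.), 0 °C → rt
Reagents that add atoms: acetic anhydride, CC(=O)OC(C)=O
Why: Base-mediated SN2 opening of the terminal epoxide carbon by the phenoxide of 7 gives the 2-aryloxy-1-arylethanol 12, which is acetylated in the same flask (DMAP-catalysed acylation); the benzylic carbinol centre is racemic and is erased in the next step.

Step 8
Reactants: 13 rac-2-[2-formyl-3,5-bis(methoxymethoxy)-4-prenylphenoxy]-1-{3-prenyl-4-[tri(propan-2-yl)silyloxy]phenyl}ethyl acetate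
Product: 16 (3R)-3-(4-hydroxy-3-prenylphenyl)-5,7-bis(methoxymethoxy)-6-prenyl-2,3-dihydro-4H-chromen-4-one, via cesium phenoxide 14 (not isolated), via para-quinone methide 15 (not isolated)
Conditions: (5aS,10bR)-2-(pentafluorophenyl)-5a,10b-dihydro-4H,6H-indeno[2,1-b][1,2,4]triazolo[4,3-d][1,4]oxazin-2-ium tetrafluoroborate (20 mol%), CsF (1.1 equiv), 18-crown-6 (20 mol%), 4 Å MS, THF (0.02 M), 0 °C; AcOH quench
Reagents that add atoms: none
Why: Proposed new method: fluoride removes the TIPS group, phenoxide 14 expels acetate to give the planar para-quinone methide 15 (both enantiomers of 13 converge), and the chiral triazolylidene turns the tethered aldehyde into a carbene-bound acyl anion equivalent (Breslow-type enaminol) that adds 1,6 to the exocyclic carbon in a 6-exo closure driven by re-aromatisation of ring B, the aminoindanol backbone shielding one face so that C3 is formed as R, while the weakly basic fluoride/acetate medium at 0 °C and the acid quench protect the new α-aryl ketone centre; the closest known reactions are the enantioselective intramolecular Stetter reaction giving 3-substituted chroman-4-ones and the carbene-catalysed 1,6-addition of aldehydes to para-quinone methides.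

Step 9
Reactants: 16 (3R)-3-(4-hydroxy-3-prenylphenyl)-5,7-bis(methoxymethoxy)-6-prenyl-2,3-dihydro-4H-chromen-4-one
Product: 17 (3R)-5,7-dihydroxy-3-(4-hydroxy-3-prenylphenyl)-6-prenyl-2,3-dihydro-4H-chromen-4-one (CNP0206440.1)
Conditions: ZnBr2 (2 equiv), n-PrSH (4 equiv), CH2Cl2, 0 °C, 10 min
Reagents that add atoms: none
Why: Lewis acid-assisted thiolytic cleavage of the two aryl MOM acetals (the carbonyl-chelated 5-O and the para-acyl 7-O ethers are the most labile kind) is over in minutes at 0 °C, so the enolisable C3–H set in step 8 and the acid-sensitive prenyl groups are not exposed to protic acid; no stereocentre is formed.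

**Compound list**
1 | 2,4,6-trihydroxybenzaldehyde | O=Cc1c(O)cc(O)cc1O | starting material
2 | 2-hydroxy-4,6-bis(methoxymethoxy)benzaldehyde | O=Cc1c(O)cc(OCOC)cc1OCOC | intermediate
3 | 1-bromo-3-methylbut-2-ene (prenyl bromide) | CC(C)=CCBr | starting material
4 | 2,4-bis(methoxymethoxy)-6-[(3-methylbut-2-en-1-yl)oxy]benzaldehyde | O=Cc1c(OCC=C(C)C)cc(OCOC)cc1OCOC | intermediate
5 | rac-2,4-bis(methoxymethoxy)-5-(2-methylbut-3-en-2-yl)-6-oxocyclohexa-1,3-diene-1-carbaldehyde (ortho-dienone, not isolated) | O=CC1=C(OCOC)C=C(OCOC)C(C(C)(C)C=C)C1=O | intermediate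
6 | rac-2,4-bis(methoxymethoxy)-3-(3-methylbut-2-en-1-yl)-6-oxocyclohexa-1,4-diene-1-carbaldehyde (para-dienone, not isolated) | O=CC1=C(OCOC)C(CC=C(C)C)C(OCOC)=CC1=O | intermediate
7 | 6-hydroxy-2,4-bis(methoxymethoxy)-3-(3-methylbut-2-en-1-yl)benzaldehyde | O=Cc1c(O)cc(OCOC)c(CC=C(C)C)c1OCOC | intermediate
8 | 4-hydroxybenzaldehyde | O=Cc1ccc(O)cc1 | starting material
9 | 4-hydroxy-3-(3-methylbut-2-en-1-yl)benzaldehyde | O=Cc1ccc(O)c(CC=C(C)C)c1 | intermediate
10 | 3-(3-methylbut-2-en-1-yl)-4-[tri(propan-2-yl)silyloxy]benzaldehyde | O=Cc1ccc(O[Si](C(C)C)(C(C)C)C(C)C)c(CC=C(C)C)c1 | intermediate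
11 | rac-2-{3-(3-methylbut-2-en-1-yl)-4-[tri(propan-2-yl)silyloxy]phenyl}oxirane | CC(C)=CCc1cc(C2CO2)ccc1O[Si](C(C)C)(C(C)C)C(C)C | intermediate
12 | rac-6-(2-hydroxy-2-{3-(3-methylbut-2-en-1-yl)-4-[tri(propan-2-yl)silyloxy]phenyl}ethoxy)-2,4-bis(methoxymethoxy)-3-(3-methylbut-2-en-1-yl)benzaldehyde (not isolated) | O=Cc1c(OCC(O)c2ccc(O[Si](C(C)C)(C(C)C)C(C)C)c(CC=C(C)C)c2)cc(OCOC)c(CC=C(C)C)c1OCOC | intermediate
13 | rac-2-[2-formyl-3,5-bis(methoxymethoxy)-4-(3-methylbut-2-en-1-yl)phenoxy]-1-{3-(3-methylbut-2-en-1-yl)-4-[tri(propan-2-yl)silyloxy]phenyl}ethyl acetate | O=Cc1c(OCC(OC(C)=O)c2ccc(O[Si](C(C)C)(C(C)C)C(C)C)c(CC=C(C)C)c2)cc(OCOC)c(CC=C(C)C)c1OCOC | intermediate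
14 | rac-cesium 4-{1-acetoxy-2-[2-formyl-3,5-bis(methoxymethoxy)-4-(3-methylbut-2-en-1-yl)phenoxy]ethyl}-2-(3-methylbut-2-en-1-yl)phenolate (not isolated) | [Cs+].[O-]c1ccc(C(COc2cc(OCOC)c(CC=C(C)C)c(OCOC)c2C=O)OC(C)=O)cc1CC=C(C)C | intermediate
15 | 2,4-bis(methoxymethoxy)-3-(3-methylbut-2-en-1-yl)-6-{2-[3-(3-methylbut-2-en-1-yl)-4-oxocyclohexa-2,5-dien-1-ylidene]ethoxy}benzaldehyde (para-quinone methide, not isolated) | O=Cc1c(OCC=C2C=CC(=O)C(CC=C(C)C)=C2)cc(OCOC)c(CC=C(C)C)c1OCOC | intermediate
16 | (3R)-3-[4-hydroxy-3-(3-methylbut-2-en-1-yl)phenyl]-5,7-bis(methoxymethoxy)-6-(3-methylbut-2-en-1-yl)-2,3-dihydro-4H-chromen-4-one | CC(C)=CCc1cc([C@@H]2COc3cc(OCOC)c(CC=C(C)C)c(OCOC)c3C2=O)ccc1O | intermediate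
17 | (3R)-5,7-dihydroxy-3-[4-hydroxy-3-(3-methylbut-2-en-1-yl)phenyl]-6-(3-methylbut-2-en-1-yl)-2,3-dihydro-4H-chromen-4-one (CNP0206440.1) | CC(C)=CCc1cc([C@@H]2COc3cc(O)c(CC=C(C)C)c(O)c3C2=O)ccc1O | target

**Step count**
Total: 9 steps (the one-pot operations of steps 3, 7 and 8 counted once each). Longest linear sequence: 6 steps (1, 2, 3, 7, 8, 9).

**Three steps most likely to fail, with fallbacks**

Step 8. This is a new closure. The dangers are slow carbene addition to the hindered 2,6-dioxygenated aldehyde, tautomerisation of 15 to a 4-hydroxystyryl ether, and loss of ee at the α-aryl ketone in the fluoride/acetate medium. The fallback sets out from 13 and comes back at 16; it gives up enantiocontrol in the C–C bond formation and sets C3 afterwards by dynamic kinetic resolution. Compound 13 is cyclised with an achiral, more nucleophilic carbene (2-mesityl-6,7-dihydro-5H-pyrrolo[2,1-c][1,2,4]triazol-2-ium chloride 20 mol%, CsF, THF, rt) to racemic 3-(4-hydroxy-3-prenylphenyl)-5,7-bis(methoxymethoxy)-6-prenylchroman-4-one F1. Transfer hydrogenation (RuCl[(R,R)-TsDPEN](p-cymene), HCO2H/Et3N, EtOAc, rt), in which the amine keeps C3 epimerising and only the 3R ketone is reduced, gives cis-(3R,4R)-3-(4-hydroxy-3-prenylphenyl)-5,7-bis(methoxymethoxy)-6-prenylchroman-4-ol F2. Oxidation of the activated benzylic alcohol with MnO2 (CH2Cl2, rt) returns the ketone 16 with C3 intact.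

Step 7. The weakly nucleophilic chelated phenoxide needs heat to open the epoxide, and under those conditions the aryl silyl ether may be lost or the benzylic carbon attacked instead. The fallback sets out from 11 (with 7) and comes back at 13; it forms the ether bond by Mitsunobu reaction under neutral conditions instead of by epoxide opening with phenoxide. Epoxide 11 is opened at its benzylic carbon with acetic acid (AcOH, CH2Cl2, rt) to rac-2-hydroxy-1-{3-prenyl-4-[tri(propan-2-yl)silyloxy]phenyl}ethyl acetate F3, which is used at once to avoid acyl migration. Its primary hydroxyl is joined to the acidic phenol 7 by Mitsunobu etherification (PPh3, DIAD, THF, 0 °C), which gives 13 directly.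

Step 9. Cleavage itself is safe, but C3 may partly epimerise or a prenyl group may close onto a neighbouring phenol. The fallback sets out from 16 and comes back at 17; it stops protecting C3 during deprotection and re-sets it at the very end by enantioselective protonation. The MOM ethers are removed robustly (1 M HCl, MeOH, rt) to give the target as its racemate, rac-5,7-dihydroxy-3-(4-hydroxy-3-prenylphenyl)-6-prenylchroman-4-one F4. Persilylation (TMSOTf, Et3N, CH2Cl2, 0 °C) gives the silyl enol ether 4,5,7-tris(trimethylsilyloxy)-6-prenyl-3-[3-prenyl-4-(trimethylsilyloxy)phenyl]-2H-chromene F5. Catalytic enantioselective protonation of the enol ether follows, with (S)-3,3'-bis(2,4,6-triisopropylphenyl)-1,1'-binaphthalene-2,2'-diyl N-(trifluoromethanesulfonyl)thiophosphoramide (5 mol%; the mirror image if the sense proves opposite) and PhOH (1.1 equiv) in toluene at rt, a method known for 2-aryl cyclic ketone enol silanes. It gives (3R)-5,7-bis(trimethylsilyloxy)-6-prenyl-3-[3-prenyl-4-(trimethylsilyloxy)phenyl]chroman-4-one F6, whose aryl silyl ethers fall off on neutral aqueous methanol work-up to give 17.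

**Further compounds**
F1 | step 8 | rac-3-[4-hydroxy-3-(3-methylbut-2-en-1-yl)phenyl]-5,7-bis(methoxymethoxy)-6-(3-methylbut-2-en-1-yl)-2,3-dihydro-4H-chromen-4-one | CC(C)=CCc1cc(C2COc3cc(OCOC)c(CC=C(C)C)c(OCOC)c3C2=O)ccc1O
F2 | step 8 | (3R,4R)-3-[4-hydroxy-3-(3-methylbut-2-en-1-yl)phenyl]-5,7-bis(methoxymethoxy)-6-(3-methylbut-2-en-1-yl)-3,4-dihydro-2H-chromen-4-ol | CC(C)=CCc1cc([C@@H]2COc3cc(OCOC)c(CC=C(C)C)c(OCOC)c3[C@@H]2O)ccc1O
F3 | step 7 | rac-2-hydroxy-1-{3-(3-methylbut-2-en-1-yl)-4-[tri(propan-2-yl)silyloxy]phenyl}ethyl acetate | CC(=O)OC(CO)c1ccc(O[Si](C(C)C)(C(C)C)C(C)C)c(CC=C(C)C)c1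
F4 | step 9 | rac-5,7-dihydroxy-3-[4-hydroxy-3-(3-methylbut-2-en-1-yl)phenyl]-6-(3-methylbut-2-en-1-yl)-2,3-dihydro-4H-chromen-4-one | CC(C)=CCc1cc(C2COc3cc(O)c(CC=C(C)C)c(O)c3C2=O)ccc1O
F5 | step 9 | 4,5,7-tris(trimethylsilyloxy)-6-(3-methylbut-2-en-1-yl)-3-[3-(3-methylbut-2-en-1-yl)-4-(trimethylsilyloxy)phenyl]-2H-chromene | CC(C)=CCc1cc(C2=C(O[Si](C)(C)C)c3c(O[Si](C)(C)C)c(CC=C(C)C)c(O[Si](C)(C)C)cc3OC2)ccc1O[Si](C)(C)C
F6 | step 9 | (3R)-5,7-bis(trimethylsilyloxy)-6-(3-methylbut-2-en-1-yl)-3-[3-(3-methylbut-2-en-1-yl)-4-(trimethylsilyloxy)phenyl]-2,3-dihydro-4H-chromen-4-one | CC(C)=CCc1cc([C@@H]2COc3cc(O[Si](C)(C)C)c(CC=C(C)C)c(O[Si](C)(C)C)c3C2=O)ccc1O[Si](C)(C)C
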